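## Analysis of the target

The target is a 9,13;15,16-diepoxylabdane. Rings A and B form a trans-fused decalin; ring C is a tetrahydrofuran spiro-fused at C9 (oxygen between C9 and C13); ring D is a 2,3-dihydrofuran (C14=C15–O–C16) spiro-fused at C13. There are six stereocentres (C4, C5, C8, C9, C10, C13); five are fully substituted, and C8, C9 and C10 are contiguous. The C20 methyl is β and H-5 is α. The acetoxymethyl group C19 is axial on C4, cis to C20. The C9–O bond is α and the C8 acetate is β and axial, trans-diaxial to it, with the C17 methyl equatorial. C13 is R, with C16 on the C8 side of ring C. The enol ether of ring D is acid-labile (ring C opens and a furan forms), and the tertiary α-acetoxy ketone is base-sensitive (acyl shift, ketol rearrangement). The hard points are the crowded C8–C9–C10 triad, the remote quaternary C13 that the decalin cannot control, and the oxidised C19, which the common chiral-pool labdanes lack. The strategy rests on one feature: rings A and B, with quaternary C4 and C10 and hydrogen at C5, are the head-to-tail fold of a farnesyl-type chain, and C8 (oxygenated) together with C11 (on C9) sit at the oxidation level of an acetoacetate unit that can end that fold.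

## Retrosynthetic reasoning

37 from 36 (C7=O). The α-acetoxy ketone is the most base-sensitive array, so it is unveiled last by oxidising the 7α-alcohol. The forward step must oxidise a hindered axial alcohol without acid, because ring D is already present.

36 from 35 (O–C15 of ring D). Cutting the enol-ether C–O bond gives a homopropargylic alcohol that is an isomer of ring D. C13 already exists, and the closure runs under amine base after all acid steps are over.

35 from 34 and 33 (C8–OAc and C7–O). C8 needs its oxygen on the β face, syn to C20, where no oxidant adds directly. An α-epoxide on C7–C8, opened trans-diaxially by a carboxylic acid, puts the nucleophile on that face at the tertiary carbon and delivers the acetate without a hindered acylation. The forward steps must epoxidise from the α face and open at C8.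

33 from 32, 31 and 30 (O–C13 of ring C). C9 keeps its oxygen and C13 becomes the tertiary carbon of an ethynyl epoxide. The closure is a 5-exo opening with inversion, so C13 is set by reagent control in the epoxide. Cutting O–C9 instead would need an electrophilic C9 between two quaternary carbons. The silyl ethers of 30 are exchanged for the C19 acetate (31, 32) before closure, because afterwards the freed C16 hydroxyl would compete.

30 from 29, 28 and 27 (C14≡C15 and the C13 epoxide). The alkyne comes from an aldehyde by one-carbon homologation. The epoxy aldehyde 29 comes from epoxy alcohol 28, the Sharpless product of the 2-substituted allylic alcohol 27. This turns an achiral 1,1-disubstituted alkene into the C13 stereocentre.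

27 from 24 and 25 (C12–C13), and 24 from 23, 22 and 21 (C11=C12). An sp3–sp2 cross-coupling joins the hydroborated vinyl group of 24 to bromoalkene 25. The vinyl group comes from the C11 aldehyde and that from the ester, so the ester carbon of the cyclisation product becomes C11.

21 from 20 and 19 (C8–C17). The methyl group is put on through the enol triflate of the C8 ketone. The resulting C7=C8 alkene is a robust mask for the acetoxy ketone during the side-chain work.

19 from 18 and 17 (C9–O). The C9 oxygen is introduced at the only doubly activated position, by hydroxylation of the β-keto ester enolate from the face opposite C20, then silylated.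

17 from 16 and 15 (C3–O). The C3 hydroxyl, the price of epoxide initiation, is removed by radical deoxygenation.

15 from 14 (C4–C5 and C9–C10). Both ring bonds are cut at once to give the acyclic epoxy keto ester. This removes two rings and three stereocentres in one step and traces absolute configuration to one epoxide.

14 from 12 and 13 (C6–C7). The allylic bromide alkylates the terminal carbon of the acetoacetate dianion.

12 from 11, 10, 9, 8 and 7 (epoxide and protecting groups). The epoxide comes from the Z allylic alcohol 7 by Sharpless epoxidation. The Z geometry places the oxygenated carbon cis to the chain, which becomes axial C19.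

7 from 6, and 6 from 4 and 5 (C3=C4); 4 from 3, 2 and 1. A Z-selective olefination of aldehyde 4 with phosphonate 5 sets the alkene. The aldehyde comes from cleavage of the distal alkene of protected geraniol.

## Alternatives that were turned down

Alternative 1: Cut C13–C14 and close ring D as a γ-lactone by carbenoid C–H insertion. A dirhodium catalyst (Rh2(OAc)4 or a carboxamidate) would decompose the C16 diazoacetate A2, and the carbenoid would insert into the tertiary C13–H bond to give spiro lactone A1 with retention.
- For: the C–H bond is next to the ring C oxygen and tertiary, and the five-membered transition state is favoured. The quaternary centre is made by direct C–C bond formation from a C–H stereocentre that is easier to set. On that point it is stronger than the chosen route, which needs epoxidation, oxidation and homologation for C13 and C14.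
- Against: an acceptor-only carbenoid is unselective. Oxonium ylide formation at the ring C oxygen, insertion at C12–H or C16–H and dimerisation all compete.
- Against: A1 must still be reduced to the lactol and dehydrated. That hydride step is incompatible with the C7 ketone and the acetates, so all ring B oxidation would follow on a molecule that already carries the enol ether.
- Comparison: the chosen route makes ring D by a redox-free isomerisation and supplies the decalin that A2 presupposes.

Alternative 2: Cut ring B at C7–C8 after cleaving the C7=C8 alkene. A triazolium-derived carbene with Et3N would turn the C7 aldehyde of seco compound A4 into an acyl anion equivalent that adds to the C8 methyl ketone, giving hydroxy ketone A3.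
- For: one redox-neutral C–C bond formation gives the 8-hydroxy-8-methyl-7-ketone directly. That is more direct than the five operations the chosen route spends on C7 and C8.
- Against: nothing in A4 dictates that the hydroxyl ends axial and syn to C20. The addition is reversible, so the more stable epimer (equatorial hydroxyl) is the likely outcome.
- Against: the aldehyde enolate can instead close a five-membered ring on the ketone, and the tertiary alcohol must then be acetylated in a crowded site.
- Comparison: the step opens and recloses a ring the cyclisation already provides. The chosen route sets C8 by a stereospecific trans-diaxial epoxide opening that also delivers the acetate.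

Alternative 3: Cut O–C9. Mild acid would activate the 8β,9β-epoxide A6, and the tertiary C13 hydroxyl would attack C9 from the α face to give diol A5 with ring C closed.
- For: one epoxide sets both C8 and C9, and the trans-diaxial 8β-O/9α-O array is the natural outcome. For this pair it is stronger than the chosen route, which uses separate steps.
- Against: it needs epoxidation of a tetrasubstituted alkene on the face syn to C20, possible only through the directing 7β-hydroxyl.
- Against: a tertiary alcohol must attack a fully substituted carbon next to quaternary C10. Cation character at C9 invites a 1,2-shift of the C20 methyl or 6-endo attack at C8.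
- Against: C13 would have to be set as a tertiary propargylic alcohol by addition to a remote ketone, which is less reliable than an allylic-alcohol epoxidation.
- Comparison: the chosen route offers reagent control at C13 and a nucleophilic C9 oxygen.

All three place their key step late on an advanced intermediate and presuppose an enantiopure, C19-oxygenated decalin. The chosen strategy builds exactly that early, from cheap material.

Key step: step 10

Remark: labdane numbering is used throughout (C1–C10 decalin, C11–C16 side chain, C17 on C8, C18 and C19 on C4, C20 on C10); α is the face opposite the C10 methyl group.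

## Route

Step 1
Reactants: 1 geraniol
Product: 2 geranyl 4-methoxybenzyl ether
Conditions: NaH, Bu4NI (cat.), THF/DMF, 0 °C to rt; 4-methoxybenzyl chloride
Reagents that add atoms: 4-methoxybenzyl chloride, COc1ccc(CCl)cc1
Why: Williamson ether synthesis. Unlike an acetate, this ether survives the ester reduction of step 4 and is later removed oxidatively beside an epoxide and a silyl ether.

Step 2
Reactants: 2 geranyl 4-methoxybenzyl ether
Product: 4 (4E)-6-(4-methoxybenzyloxy)-4-methylhex-4-enal, via 6,7-epoxygeranyl 4-methoxybenzyl ether 3 (not isolated)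
Conditions: mCPBA, CH2Cl2, −20 to 0 °C; then H5IO6, THF/H2O, 0 °C
Reagents that add atoms: 3-chloroperoxybenzoic acid, OOC(=O)c1cccc(Cl)c1
Why: Prilezhaev epoxidation picks the distal alkene, since the 2,3-alkene is deactivated by the allylic oxygen. Periodic acid then hydrolyses the epoxide and cleaves the glycol to the aldehyde.

Step 3
Reactants: 4 (4E)-6-(4-methoxybenzyloxy)-4-methylhex-4-enal; 5 ethyl 2-(diphenoxyphosphoryl)propanoate
Product: 6 ethyl (2Z,6E)-8-(4-methoxybenzyloxy)-2,6-dimethylocta-2,6-dienoate
Conditions: NaH, THF, −78 to 0 °C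
Reagents that add atoms: none
Why: Z-selective Horner–Wadsworth–Emmons olefination. The diaryl phosphonate collapses from the kinetic adduct, so the ester ends cis to the chain; this geometry later makes C19 axial.

Step 4
Reactants: 6 ethyl (2Z,6E)-8-(4-methoxybenzyloxy)-2,6-dimethylocta-2,6-dienoate
Product: 7 (2Z,6E)-8-(4-methoxybenzyloxy)-2,6-dimethylocta-2,6-dien-1-ol
Conditions: i-Bu2AlH, CH2Cl2, −78 °C; aqueous potassium sodium tartrate
Reagents that add atoms: none
Why: 1,2-reduction of the enoate to the allylic alcohol; the benzyl ether and both alkenes are inert and the Z geometry is kept.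

Step 5
Reactants: 7 (2Z,6E)-8-(4-methoxybenzyloxy)-2,6-dimethylocta-2,6-dien-1-ol
Product: 8 {(2R,3S)-3-[(3E)-5-(4-methoxybenzyloxy)-3-methylpent-3-en-1-yl]-2-methyloxiran-2-yl}methanol
Conditions: Ti(OiPr)4, D-(−)-diethyl tartrate, t-BuOOH, 4 Å molecular sieves, CH2Cl2, −25 °C
Reagents that add atoms: tert-butyl hydroperoxide, CC(C)(C)OO
Why: Sharpless asymmetric epoxidation. With D-(−)-tartrate the Z 2-methyl allylic alcohol should give the (2R,3S) epoxide, which fixes C3 and, through inversion in step 10, C4; the other alkene has no directing hydroxyl.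

Step 6
Reactants: 8 the (2R,3S) epoxy alcohol
Product: 9 tert-butyldimethylsilyl ether of 8
Conditions: TBSCl, imidazole, DMF, 0 °C to rt
Reagents that add atoms: tert-butyldimethylsilyl chloride, CC(C)(C)[Si](C)(C)Cl
Why: Silylation of the primary alcohol; the silyl ether is non-participating in the cationic cyclisation and survives every step up to step 24.

Step 7
Reactants: 9 silyl ether of 8
Product: 10 (2E)-5-[(2S,3R)-3-(tert-butyldimethylsilyloxymethyl)-3-methyloxiran-2-yl]-3-methylpent-2-en-1-ol
Conditions: DDQ, CH2Cl2/pH 7 buffer, 0 °C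
Reagents that add atoms: none
Why: Oxidative cleavage of the 4-methoxybenzyl ether by hydride abstraction; epoxide, silyl ether and alkene are untouched under buffered conditions.

Step 8
Reactants: 10 epoxy allylic alcohol
Product: 12 tert-butyl{[(2R,3S)-3-[(3E)-5-bromo-3-methylpent-3-en-1-yl]-2-methyloxiran-2-yl]methoxy}dimethylsilane, via allylic mesylate 11 (not isolated)
Conditions: MsCl, Et3N, CH2Cl2, −40 °C; then LiBr, THF, 0 °C
Reagents that add atoms: lithium bromide, [Li+].[Br-]
Why: Sulfonylation then SN2 displacement by bromide under non-acidic conditions, so the epoxide is not opened and the E alkene is kept.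

Step 9
Reactants: 12 epoxy allylic bromide; 13 methyl acetoacetate
Product: 14 methyl (6E,10S,11R)-12-(tert-butyldimethylsilyloxy)-10,11-epoxy-7,11-dimethyl-3-oxododec-6-enoate
Conditions: 13, NaH then n-BuLi, THF, 0 °C; then 12, 0 °C
Reagents that add atoms: none
Why: Alkylation of the acetoacetate dianion at its terminal carbon by the primary allylic bromide (SN2), forming C6–C7; the epoxide is far less electrophilic at 0 °C.

Step 10
Reactants: 14 epoxy keto ester
Product: 15 methyl 19-(tert-butyldimethylsilyloxy)-3β-hydroxy-8-oxo-12,13,14,15,16,17-hexanorlabdan-11-oate (5α-H, 9α-H, 10β-methyl)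
Conditions: SnCl4, CH2Cl2, −78 °C; aqueous NaHCO3
Reagents that add atoms: none
Why: Lewis-acid epoxy-polyene bicyclisation ended by a β-keto ester, a known reaction type. SnCl4 holds the keto ester as its chelated enol and activates the epoxide, which opens at tertiary C4. Ring A closes 6-endo at the C5=C10 alkene, with C5 attacking C4 anti to the leaving oxygen; ring B closes 6-endo when enol carbon C9 takes the C10 cation. Both closures pass through chair transition states, so the E alkene gives anti addition and the trans fusion with C20 β and H-5 α. C4 is set by inversion of the epoxide, and the silyloxymethyl group, cis to the chain, ends axial as C19. C3 keeps its oxygen as the equatorial 3β-hydroxyl, and C9 settles with the ester equatorial because it is epimerisable. Absolute configuration at all centres comes from the Sharpless epoxide. The step needs alkene participation at C4 before a 1,2-hydride shift from the CH2OSi group, and C- rather than O-capture by the enol; the concerted anti opening and the tin chelate should secure both.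

Step 11
Reactants: 15 3β-hydroxy keto ester
Product: 16 3β-O-(imidazol-1-ylthiocarbonyl) derivative of 15
Conditions: 1,1'-thiocarbonyldiimidazole, DMAP, toluene, 90 °C
Reagents that add atoms: 1,1'-thiocarbonyldiimidazole, S=C(n1ccnc1)n1ccnc1
Why: Thioacylation of the only hydroxyl, the first half of a Barton–McCombie deoxygenation; the keto ester is in its keto form and does not react.

Step 12
Reactants: 16 thiocarbonylimidazolide
Product: 17 methyl 19-(tert-butyldimethylsilyloxy)-8-oxo-12,13,14,15,16,17-hexanorlabdan-11-oate
Conditions: Bu3SnH, AIBN (cat.), toluene, 100 °C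
Reagents that add atoms: none
Why: Barton–McCombie radical chain. The stannyl radical adds to C=S, the C3–O bond fragments and the secondary C3 radical takes hydrogen from the stannane; no stereocentre is touched.

Step 13
Reactants: 17 keto ester
Product: 18 methyl 19-(tert-butyldimethylsilyloxy)-9α-hydroxy-8-oxo-12,13,14,15,16,17-hexanorlabdan-11-oate
Conditions: KN(SiMe3)2, THF, −78 °C; then 2-(phenylsulfonyl)-3-phenyloxaziridine, −78 °C
Reagents that add atoms: 2-(phenylsulfonyl)-3-phenyloxaziridine, O=S(=O)(c1ccccc1)N1OC1c1ccccc1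
Why: Electrophilic α-hydroxylation of the β-keto ester enolate. C9 is the most acidic position, and the oxidant comes from the α face, anti to the axial C20 methyl on the neighbouring carbon, giving 9α-OH with the ester β.

Step 14
Reactants: 18 9α-hydroxy keto ester
Product: 19 9α-triethylsilyl ether of 18
Conditions: Et3SiOTf, 2,6-lutidine, CH2Cl2, −78 to 0 °C
Reagents that add atoms: triethylsilyl trifluoromethanesulfonate, CC[Si](CC)(CC)OS(=O)(=O)C(F)(F)F
Why: Silyl triflate silylation of a hindered tertiary alcohol. The ether keeps the C9 oxygen out of the enolate chemistry of step 15 and stops it opening the side-chain epoxide early in steps 21 to 23, which would erase the C13 information.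

Step 15
Reactants: 19 silylated keto ester
Product: 20 methyl 19-(tert-butyldimethylsilyloxy)-9α-(triethylsilyloxy)-8-(trifluoromethylsulfonyloxy)-12,13,14,15,16,17-hexanorlabd-7-en-11-oate
Conditions: KN(SiMe3)2, THF, −78 °C; then PhNTf2, −78 to 0 °C
Reagents that add atoms: N-phenylbis(trifluoromethanesulfonimide), FC(F)(F)S(=O)(=O)N(c1ccccc1)S(=O)(=O)C(F)(F)F
Why: Enolate O-triflation. With C9 quaternary the ketone can enolise only toward C7, so a single enol triflate should form.

Step 16
Reactants: 20 enol triflate
Product: 21 methyl 19-(tert-butyldimethylsilyloxy)-9α-(triethylsilyloxy)-12,13,14,15,16-pentanorlabd-7-en-11-oate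
Conditions: Me2Zn, Pd(PPh3)4 (cat.), THF, 0 to 50 °C
Reagents that add atoms: dimethylzinc, C[Zn]C
Why: Negishi cross-coupling of the enol triflate installs C17 on C8; the organozinc does not touch the hindered ester.

Step 17
Reactants: 21 unsaturated ester
Product: 22 19-(tert-butyldimethylsilyloxy)-9α-(triethylsilyloxy)-12,13,14,15,16-pentanorlabd-7-en-11-ol
Conditions: LiAlH4, Et2O, 0 °C to rt
Reagents that add atoms: none
Why: Hydride reduction of the ester to the primary alcohol; the trisubstituted alkene and the silyl ethers are inert.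

Step 18
Reactants: 22 C11 alcohol
Product: 23 19-(tert-butyldimethylsilyloxy)-9α-(triethylsilyloxy)-12,13,14,15,16-pentanorlabd-7-en-11-al
Conditions: Dess–Martin periodinane, NaHCO3, CH2Cl2, rt
Reagents that add atoms: none
Why: Dess–Martin oxidation; the aldehyde has no α-hydrogen, so it can neither enolise nor move into conjugation.

Step 19
Reactants: 23 C11 aldehyde
Product: 24 19-(tert-butyldimethylsilyloxy)-9α-(triethylsilyloxy)-13,14,15,16-tetranorlabda-7,11-diene
Conditions: Ph3PCH3Br, KOt-Bu, THF, 0 °C to rt
Reagents that add atoms: methyltriphenylphosphonium bromide, C[P+](c1ccccc1)(c1ccccc1)c1ccccc1.[Br-]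
Why: Wittig methylenation adds C12; the non-stabilised ylide is reactive enough for a neopentyl aldehyde.

Step 20
Reactants: 24 C9 vinyl compound; 25 2-bromoprop-2-en-1-ol
Product: 27 19-(tert-butyldimethylsilyloxy)-9α-(triethylsilyloxy)-15-norlabda-7,13(16)-dien-14-ol, via C12 alkylborane 26 (not isolated)
Conditions: 9-BBN, THF, rt to 50 °C; then 25, Pd(dppf)Cl2 (cat.), AsPh3, Cs2CO3, DMF/H2O, rt
Reagents that add atoms: none
Why: Anti-Markovnikov hydroboration of the monosubstituted alkene (the trisubstituted C7=C8 alkene is too hindered for 9-BBN), then B-alkyl Suzuki–Miyaura coupling forms C12–C13. The free hydroxyl of 25 is tolerated in the aqueous basic medium.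

Step 21
Reactants: 27 2-substituted allylic alcohol
Product: 28 (13S)-13,16-epoxy-19-(tert-butyldimethylsilyloxy)-9α-(triethylsilyloxy)-15-norlabd-7-en-14-ol
Conditions: Ti(OiPr)4 (cat.), L-(+)-diethyl tartrate, t-BuOOH, 4 Å molecular sieves, CH2Cl2, −20 °C
Reagents that add atoms: tert-butyl hydroperoxide, CC(C)(C)OO
Why: Sharpless asymmetric epoxidation of a 2-substituted allylic alcohol. L-(+)-tartrate should give the (S) epoxy alcohol by reagent control, catalytic titanium limits opening of the product, and the C7=C8 alkene has no allylic hydroxyl.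

Step 22
Reactants: 28 epoxy alcohol
Product: 29 (13R)-13,16-epoxy-19-(tert-butyldimethylsilyloxy)-9α-(triethylsilyloxy)-15-norlabd-7-en-14-al
Conditions: Dess–Martin periodinane, NaHCO3, CH2Cl2, 0 °C to rt
Reagents that add atoms: none
Why: Dess–Martin oxidation; the α-carbon is quaternary, so the epoxy aldehyde cannot epimerise (the descriptor changes only through priority).

Step 23
Reactants: 29 epoxy aldehyde
Product: 30 (13S)-13,16-epoxy-19-(tert-butyldimethylsilyloxy)-9α-(triethylsilyloxy)labd-7-en-14-yne
Conditions: dimethyl (1-diazo-2-oxopropyl)phosphonate, K2CO3, MeOH, 0 °C to rt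
Reagents that add atoms: dimethyl (1-diazo-2-oxopropyl)phosphonate, COP(=O)(OC)C(=[N+]=[N-])C(C)=O
Why: Seyferth–Gilbert homologation in the Ohira–Bestmann modification turns the aldehyde into the terminal alkyne and adds C15; the epoxide configuration is not involved.

Step 24
Reactants: 30 bis-silyl ethynyl epoxide
Product: 31 (13S)-13,16-epoxylabd-7-en-14-yne-9α,19-diol
Conditions: Bu4NF, AcOH, THF, rt to 40 °C
Reagents that add atoms: none
Why: Fluoride cleaves both silyl ethers; the acetic acid buffer keeps the tertiary alkoxide from forming and attacking the epoxide under basic conditions.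

Step 25
Reactants: 31 diol
Product: 32 (13S)-13,16-epoxy-9α-hydroxylabd-7-en-14-yn-19-yl acetate
Conditions: Ac2O, pyridine, DMAP (cat.), CH2Cl2, 0 °C
Reagents that add atoms: acetic anhydride, CC(=O)OC(C)=O
Why: Acylation of the primary alcohol only; the tertiary C9 hydroxyl lies between two fully substituted carbons and should not react. It is done here because after step 26 the C16 hydroxyl would compete.

Step 26
Reactants: 32 hydroxy ethynyl epoxide
Product: 33 (13R)-9α,13-epoxy-16-hydroxylabd-7-en-14-yn-19-yl acetate
Conditions: (+)-10-camphorsulfonic acid (0.1 equiv), CH2Cl2, 0 °C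
Reagents that add atoms: none
Why: Acid-catalysed 5-exo epoxide opening by the C9 hydroxyl at the tertiary propargylic carbon, anti to the leaving oxygen. Inversion at C13 gives (13R) and frees the C16 hydroxyl; attack at the CH2 end would be 6-endo and anti-Markovnikov.

Step 27
Reactants: 33 spiro ether alkynol
Product: 34 (13R)-7α,8α;9α,13-diepoxy-16-hydroxylabd-14-yn-19-yl acetate
Conditions: mCPBA, NaHCO3, CH2Cl2, 0 °C
Reagents that add atoms: 3-chloroperoxybenzoic acid, OOC(=O)c1cccc(Cl)c1
Why: Prilezhaev epoxidation of the only electron-rich alkene from the α face, the β face being screened by the axial C20 methyl and by C11; the terminal alkyne is inert at 0 °C.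

Step 28
Reactants: 34 7α,8α-epoxide
Product: 35 (13R)-9α,13-epoxy-7α,16-dihydroxylabd-14-yne-8β,19-diyl diacetate
Conditions: AcOH, 40 °C
Reagents that add atoms: acetic acid, CC(=O)O
Why: Acid-catalysed epoxide opening under the Fürst–Plattner rule. Acetic acid attacks tertiary C8 axially from the β face with inversion, giving the trans-diaxial 8β-acetoxy-7α-ol and setting C8 with C17 α; the trans-diaxial array prevents acyl migration.

Step 29
Reactants: 35 homopropargylic alcohol
Product: 36 (13R)-9α,13;15,16-diepoxy-7α-hydroxylabd-14-ene-8β,19-diyl diacetate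
Conditions: Mo(CO)6 (0.25 equiv), Et3N, Et2O, hν (350 nm); then 35, rt
Reagents that add atoms: none
Why: Endo-selective cycloisomerisation of a homopropargylic alcohol through a molybdenum vinylidene: the C16 oxygen adds to C15 and gives the 2,3-dihydrofuran. The amine medium preserves the enol ether and the acetates, and the 7α-hydroxyl is too remote to compete.

Step 30
Reactants: 36 7α-alcohol
Product: 37 (13R)-9α,13;15,16-diepoxy-7-oxolabd-14-ene-8β,19-diyl diacetate (target)
Conditions: Dess–Martin periodinane, pyridine, CH2Cl2, 0 °C to rt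
Reagents that add atoms: none
Why: Dess–Martin oxidation of the axial secondary alcohol, buffered with pyridine so that the enol ether sees no acid; C8 is quaternary, so no stereocentre can epimerise.

## Compound list

1 | geraniol, (2E)-3,7-dimethylocta-2,6-dien-1-ol | CC(C)=CCC/C(C)=C/CO | starting material
2 | geranyl 4-methoxybenzyl ether | CC(C)=CCC/C(C)=C/COCc1ccc(OC)cc1 | intermediate
3 | 6,7-epoxygeranyl 4-methoxybenzyl ether (racemic epoxide) | CC1(C)OC1CC/C(C)=C/COCc1ccc(OC)cc1 | intermediate (not isolated)
4 | (4E)-6-(4-methoxybenzyloxy)-4-methylhex-4-enal | O=CCC/C(C)=C/COCc1ccc(OC)cc1 | intermediate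
5 | ethyl 2-(diphenoxyphosphoryl)propanoate | CCOC(=O)C(C)P(=O)(Oc1ccccc1)Oc1ccccc1 | starting material
6 | ethyl (2Z,6E)-8-(4-methoxybenzyloxy)-2,6-dimethylocta-2,6-dienoate | CCOC(=O)/C(C)=C\CC/C(C)=C/COCc1ccc(OC)cc1 | intermediate
7 | (2Z,6E)-8-(4-methoxybenzyloxy)-2,6-dimethylocta-2,6-dien-1-ol | OC/C(C)=C\CC/C(C)=C/COCc1ccc(OC)cc1 | intermediate
8 | {(2R,3S)-3-[(3E)-5-(4-methoxybenzyloxy)-3-methylpent-3-en-1-yl]-2-methyloxiran-2-yl}methanol | OC[C@@]1(C)O[C@H]1CC/C(C)=C/COCc1ccc(OC)cc1 | intermediate
9 | tert-butyldimethylsilyl ether of 8 | CC(C)(C)[Si](C)(C)OC[C@@]1(C)O[C@H]1CC/C(C)=C/COCc1ccc(OC)cc1 | intermediate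
10 | (2E)-5-[(2S,3R)-3-(tert-butyldimethylsilyloxymethyl)-3-methyloxiran-2-yl]-3-methylpent-2-en-1-ol | CC(C)(C)[Si](C)(C)OC[C@@]1(C)O[C@H]1CC/C(C)=C/CO | intermediate
11 | methanesulfonate of 10 | CC(C)(C)[Si](C)(C)OC[C@@]1(C)O[C@H]1CC/C(C)=C/COS(C)(=O)=O | intermediate (not isolated)
12 | tert-butyl{[(2R,3S)-3-[(3E)-5-bromo-3-methylpent-3-en-1-yl]-2-methyloxiran-2-yl]methoxy}dimethylsilane | CC(C)(C)[Si](C)(C)OC[C@@]1(C)O[C@H]1CC/C(C)=C/CBr | intermediate
13 | methyl acetoacetate | COC(=O)CC(C)=O | starting material
14 | methyl (6E,10S,11R)-12-(tert-butyldimethylsilyloxy)-10,11-epoxy-7,11-dimethyl-3-oxododec-6-enoate | CC(C)(C)[Si](C)(C)OC[C@@]1(C)O[C@H]1CC/C(C)=C/CCC(=O)CC(=O)OC | intermediate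
15 | methyl 19-(tert-butyldimethylsilyloxy)-3β-hydroxy-8-oxo-12,13,14,15,16,17-hexanorlabdan-11-oate | CC(C)(C)[Si](C)(C)OC[C@@]1(C)[C@@H](O)CC[C@@]2(C)[C@H]1CCC(=O)[C@@H]2C(=O)OC | intermediate
16 | 3β-O-(imidazol-1-ylthiocarbonyl) derivative of 15 | CC(C)(C)[Si](C)(C)OC[C@@]1(C)[C@@H](OC(=S)n3ccnc3)CC[C@@]2(C)[C@H]1CCC(=O)[C@@H]2C(=O)OC | intermediate
17 | methyl 19-(tert-butyldimethylsilyloxy)-8-oxo-12,13,14,15,16,17-hexanorlabdan-11-oate | CC(C)(C)[Si](C)(C)OC[C@@]1(C)CCC[C@@]2(C)[C@H]1CCC(=O)[C@@H]2C(=O)OC | intermediate
18 | methyl 19-(tert-butyldimethylsilyloxy)-9α-hydroxy-8-oxo-12,13,14,15,16,17-hexanorlabdan-11-oate | CC(C)(C)[Si](C)(C)OC[C@@]1(C)CCC[C@@]2(C)[C@H]1CCC(=O)[C@]2(O)C(=O)OC | intermediate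
19 | methyl 19-(tert-butyldimethylsilyloxy)-8-oxo-9α-(triethylsilyloxy)-12,13,14,15,16,17-hexanorlabdan-11-oate | CC(C)(C)[Si](C)(C)OC[C@@]1(C)CCC[C@@]2(C)[C@H]1CCC(=O)[C@]2(O[Si](CC)(CC)CC)C(=O)OC | intermediate
20 | methyl 19-(tert-butyldimethylsilyloxy)-9α-(triethylsilyloxy)-8-(trifluoromethylsulfonyloxy)-12,13,14,15,16,17-hexanorlabd-7-en-11-oate | CC(C)(C)[Si](C)(C)OC[C@@]1(C)CCC[C@@]2(C)[C@H]1CC=C(OS(=O)(=O)C(F)(F)F)[C@]2(O[Si](CC)(CC)CC)C(=O)OC | intermediate
21 | methyl 19-(tert-butyldimethylsilyloxy)-9α-(triethylsilyloxy)-12,13,14,15,16-pentanorlabd-7-en-11-oate | CC(C)(C)[Si](C)(C)OC[C@@]1(C)CCC[C@@]2(C)[C@H]1CC=C(C)[C@]2(O[Si](CC)(CC)CC)C(=O)OC | intermediate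
22 | 19-(tert-butyldimethylsilyloxy)-9α-(triethylsilyloxy)-12,13,14,15,16-pentanorlabd-7-en-11-ol | CC(C)(C)[Si](C)(C)OC[C@@]1(C)CCC[C@@]2(C)[C@H]1CC=C(C)[C@]2(O[Si](CC)(CC)CC)CO | intermediate
23 | 19-(tert-butyldimethylsilyloxy)-9α-(triethylsilyloxy)-12,13,14,15,16-pentanorlabd-7-en-11-al | CC(C)(C)[Si](C)(C)OC[C@@]1(C)CCC[C@@]2(C)[C@H]1CC=C(C)[C@]2(O[Si](CC)(CC)CC)C=O | intermediate
24 | 19-(tert-butyldimethylsilyloxy)-9α-(triethylsilyloxy)-13,14,15,16-tetranorlabda-7,11-diene | CC(C)(C)[Si](C)(C)OC[C@@]1(C)CCC[C@@]2(C)[C@H]1CC=C(C)[C@]2(O[Si](CC)(CC)CC)C=C | intermediate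
25 | 2-bromoprop-2-en-1-ol | OCC(Br)=C | starting material
26 | 12-(9-borabicyclo[3.3.1]nonan-9-yl)-19-(tert-butyldimethylsilyloxy)-9α-(triethylsilyloxy)-13,14,15,16-tetranorlabd-7-ene | CC(C)(C)[Si](C)(C)OC[C@@]1(C)CCC[C@@]2(C)[C@H]1CC=C(C)[C@]2(O[Si](CC)(CC)CC)CCB3C4CCCC3CCC4 | intermediate (not isolated)
27 | 19-(tert-butyldimethylsilyloxy)-9α-(triethylsilyloxy)-15-norlabda-7,13(16)-dien-14-ol | CC(C)(C)[Si](C)(C)OC[C@@]1(C)CCC[C@@]2(C)[C@H]1CC=C(C)[C@]2(O[Si](CC)(CC)CC)CCC(=C)CO | intermediate
28 | (13S)-13,16-epoxy-19-(tert-butyldimethylsilyloxy)-9α-(triethylsilyloxy)-15-norlabd-7-en-14-ol | CC(C)(C)[Si](C)(C)OC[C@@]1(C)CCC[C@@]2(C)[C@H]1CC=C(C)[C@]2(O[Si](CC)(CC)CC)CC[C@@]3(CO3)CO | intermediate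
29 | (13R)-13,16-epoxy-19-(tert-butyldimethylsilyloxy)-9α-(triethylsilyloxy)-15-norlabd-7-en-14-al | CC(C)(C)[Si](C)(C)OC[C@@]1(C)CCC[C@@]2(C)[C@H]1CC=C(C)[C@]2(O[Si](CC)(CC)CC)CC[C@@]3(CO3)C=O | intermediate
30 | (13S)-13,16-epoxy-19-(tert-butyldimethylsilyloxy)-9α-(triethylsilyloxy)labd-7-en-14-yne | CC(C)(C)[Si](C)(C)OC[C@@]1(C)CCC[C@@]2(C)[C@H]1CC=C(C)[C@]2(O[Si](CC)(CC)CC)CC[C@@]3(CO3)C#C | intermediate
31 | (13S)-13,16-epoxylabd-7-en-14-yne-9α,19-diol | OC[C@@]1(C)CCC[C@@]2(C)[C@H]1CC=C(C)[C@]2(O)CC[C@@]3(CO3)C#C | intermediate
32 | (13S)-13,16-epoxy-9α-hydroxylabd-7-en-14-yn-19-yl acetate | CC(=O)OC[C@@]1(C)CCC[C@@]2(C)[C@H]1CC=C(C)[C@]2(O)CC[C@@]3(CO3)C#C | intermediate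
33 | (13R)-9α,13-epoxy-16-hydroxylabd-7-en-14-yn-19-yl acetate | CC(=O)OC[C@@]1(C)CCC[C@@]2(C)[C@H]1CC=C(C)[C@]21CC[C@](CO)(C#C)O1 | intermediate
34 | (13R)-7α,8α;9α,13-diepoxy-16-hydroxylabd-14-yn-19-yl acetate | CC(=O)OC[C@@]1(C)CCC[C@@]2(C)[C@H]1C[C@H]3O[C@@]3(C)[C@]21CC[C@](CO)(C#C)O1 | intermediate
35 | (13R)-9α,13-epoxy-7α,16-dihydroxylabd-14-yne-8β,19-diyl diacetate | CC(=O)OC[C@@]1(C)CCC[C@@]2(C)[C@H]1C[C@@H](O)[C@](C)(OC(C)=O)[C@]21CC[C@](CO)(C#C)O1 | intermediate
36 | (13R)-9α,13;15,16-diepoxy-7α-hydroxylabd-14-ene-8β,19-diyl diacetate | CC(=O)OC[C@@]1(C)CCC[C@@]2(C)[C@H]1C[C@@H](O)[C@](C)(OC(C)=O)[C@]21CC[C@]2(C=COC2)O1 | intermediate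
37 | (13R)-9α,13;15,16-diepoxy-7-oxolabd-14-ene-8β,19-diyl diacetate | CC(=O)OC[C@@]1(C)CCC[C@@]2(C)[C@H]1CC(=O)[C@](C)(OC(C)=O)[C@]21CC[C@]2(C=COC2)O1 | target

## Step count and least certain steps

Total step count: 30. Longest linear sequence: 30 steps, from 1 to 37; compounds 5, 13 and 25 are bought.

Step 10 (key step). The most likely failure is a 1,2-hydride shift from the silyloxymethyl group to the developing C4 cation, which opens the epoxide to an aldehyde. Other risks are a stop after ring A with proton loss, or capture of the C10 cation by the enol oxygen. The oxygen on C19 destabilises the C4 cation and makes these paths more competitive. Fallback: starting from 14, the keto ester is converted with NaH and TBSCl into its silyl enol ether, methyl (2Z,6E,10S,11R)-3,12-bis(tert-butyldimethylsilyloxy)-10,11-epoxy-7,11-dimethyldodeca-2,6-dienoate F1. This neutral, carbon-nucleophilic terminator is cyclised with MeAlCl2 in CH2Cl2 at −78 °C, a known epoxy-polyene cyclisation ended by an enol silyl ether. Hydrolytic work-up removes the silyl group from the keto ester and the route is rejoined at 15.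

Step 26. The tertiary C9 hydroxyl is also allylic, so acid may ionise it (loss of water to a diene) faster than the hindered oxygen attacks; a propargylic cation at C13 could also erode the configuration. Fallback: starting from 32, the C7=C8 alkene is epoxidised first with mCPBA, directed to the α face by the allylic 9α-hydroxyl, to give (13S)-7α,8α;13,16-diepoxy-9α-hydroxylabd-14-yn-19-yl acetate F2. Its C9 hydroxyl is no longer allylic. The same acid-catalysed 5-exo closure then gives 34 directly, and the route continues with step 28.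

Step 28. Proton loss from C17 (giving an exocyclic alkene) or a hydride shift from C7 may outrun capture by acetic acid on the hindered β face of C8. Fallback: starting from 34, the epoxide is opened with the smaller nucleophile water (HClO4 cat., THF/H2O, 0 °C) to (13R)-9α,13-epoxy-7α,8β,16-trihydroxylabd-14-yn-19-yl acetate F3. Cycloisomerisation as in step 29 gives (13R)-9α,13;15,16-diepoxy-7α,8β-dihydroxylabd-14-en-19-yl acetate F4, and Dess–Martin oxidation with pyridine gives (13R)-9α,13;15,16-diepoxy-8β-hydroxy-7-oxolabd-14-en-19-yl acetate F5. The tertiary hydroxyl of F5 is then acetylated under basic conditions (Ac2O, DMAP, Et3N, 40 °C), which the enol ether tolerates, and the route ends at 37.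

Step 29. The vinylidene may fail to form at the alkyne on the quaternary C13, or the propargylic C–O bond of ring C may be lost from the metal intermediate. Fallback: starting from 35, the terminal alkyne is hydroborated with dicyclohexylborane and oxidised with NaBO3. The resulting C15 aldehyde closes onto the C16 hydroxyl to give the lactol (13R)-9α,13;15,16-diepoxy-7α,15-dihydroxylabdane-8β,19-diyl diacetate F6. Dehydration of the lactol with MsCl and Et3N (−20 °C to rt), a standard route to cyclic enol ethers, gives 36; the hindered axial 7α-hydroxyl should not react under these conditions.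

## Further compounds

F1 | step 10 | methyl (2Z,6E,10S,11R)-3,12-bis(tert-butyldimethylsilyloxy)-10,11-epoxy-7,11-dimethyldodeca-2,6-dienoate | CC(C)(C)[Si](C)(C)OC[C@@]1(C)O[C@H]1CC/C(C)=C/CC/C(O[Si](C)(C)C(C)(C)C)=C/C(=O)OC
F2 | step 26 | (13S)-7α,8α;13,16-diepoxy-9α-hydroxylabd-14-yn-19-yl acetate | CC(=O)OC[C@@]1(C)CCC[C@@]2(C)[C@H]1C[C@H]3O[C@@]3(C)[C@]2(O)CC[C@@]4(CO4)C#C
F3 | step 28 | (13R)-9α,13-epoxy-7α,8β,16-trihydroxylabd-14-yn-19-yl acetate | CC(=O)OC[C@@]1(C)CCC[C@@]2(C)[C@H]1C[C@@H](O)[C@](C)(O)[C@]21CC[C@](CO)(C#C)O1
F4 | step 28 | (13R)-9α,13;15,16-diepoxy-7α,8β-dihydroxylabd-14-en-19-yl acetate | CC(=O)OC[C@@]1(C)CCC[C@@]2(C)[C@H]1C[C@@H](O)[C@](C)(O)[C@]21CC[C@]2(C=COC2)O1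
F5 | step 28 | (13R)-9α,13;15,16-diepoxy-8β-hydroxy-7-oxolabd-14-en-19-yl acetate | CC(=O)OC[C@@]1(C)CCC[C@@]2(C)[C@H]1CC(=O)[C@](C)(O)[C@]21CC[C@]2(C=COC2)O1
F6 | step 29 | (13R)-9α,13;15,16-diepoxy-7α,15-dihydroxylabdane-8β,19-diyl diacetate (lactol) | CC(=O)OC[C@@]1(C)CCC[C@@]2(C)[C@H]1C[C@@H](O)[C@](C)(OC(C)=O)[C@]21CC[C@]2(CC(O)OC2)O1
A1 | alternative 1 | spiro γ-lactone, (13R)-19-(tert-butyldimethylsilyloxy)-9α,13-epoxylabd-7-en-15,16-olide | CC(C)(C)[Si](C)(C)OC[C@@]1(C)CCC[C@@]2(C)[C@H]1CC=C(C)[C@]21CC[C@]2(CC(=O)OC2)O1
A2 | alternative 1 | C16 diazoacetate of the 9α,13-epoxy-14,15-dinorlabd-7-en-16-ol | CC(C)(C)[Si](C)(C)OC[C@@]1(C)CCC[C@@]2(C)[C@H]1CC=C(C)[C@]21CC[C@@H](COC(=O)C=[N+]=[N-])O1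
A3 | alternative 2 | 8β-hydroxy-7-ketone with rings A, B and C, C16 silyl ether and silylalkyne | CC(=O)OC[C@@]1(C)CCC[C@@]2(C)[C@H]1CC(=O)[C@](C)(O)[C@]21CC[C@](CO[Si](C)(C)C(C)(C)C)(C#C[Si](C)(C)C)O1
A4 | alternative 2 | 7,8-seco C7 aldehyde C8 methyl ketone | CC(=O)OC[C@@]1(C)CCC[C@@](C)([C@H]1CC=O)[C@]1(C(C)=O)CC[C@](CO[Si](C)(C)C(C)(C)C)(C#C[Si](C)(C)C)O1
A5 | alternative 3 | 7β,8β-diol with spiro ring C closed | CC(=O)OC[C@@]1(C)CCC[C@@]2(C)[C@H]1C[C@H](O)[C@](C)(O)[C@]21CC[C@](CO[Si](C)(C)C(C)(C)C)(C#C)O1
A6 | alternative 3 | 8β,9β-epoxide with 7β- and C13 hydroxyls | CC(=O)OC[C@@]1(C)CCC[C@@]2(C)[C@H]1C[C@H](O)[C@]1(C)O[C@]21CC[C@](O)(CO[Si](C)(C)C(C)(C)C)C#C
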